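**Retrosynthetic overview**

1. The four benzene rings are bought intact (A = 2,4,6-trihydroxyphenyl end, D = 3,4,5-trihydroxyphenyl end). The only bonds between them are three aryl–O bonds, each joining the oxygen of a 2,6-dioxygenated phenol to C1 of a 3,4,5-trioxygenated ring.
2. Each of these bonds is cut to a hindered phenoxide and a 3,4,5-trimethoxyphenyl cation equivalent: one aryl(2,4,6-trimethoxyphenyl)iodonium salt, in which an electron-rich ring that normally reacts as a nucleophile is the electrophile (metal-free ligand coupling at iodine(III)).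
3. The central methoxy group of each newly attached 3,4,5-trimethoxyphenyl ring is a latent phenol. BCl3 cleaves only this doubly flanked ether and regenerates a 2,6-dimethoxyphenol for the next arylation, so the same iodonium salt delivers rings B, C and D.
4. Order of ring attachment (no ring is constructed): A → A–B → A–B–C → A–B–C–D, then ten-fold O-demethylation with BBr3.

Assumption: the target SMILES has no stereocentre and the diaryl ether axes rotate freely, so the compound is achiral and no stereocontrol is needed.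

**Route**

Step 1
Reactants: 1 5-iodo-1,2,3-trimethoxybenzene; 2 1,3,5-trimethoxybenzene
Product: 4 (3,4,5-trimethoxyphenyl)(2,4,6-trimethoxyphenyl)iodonium tosylate, via hydroxy(tosyloxy)iodoarene 3 (not isolated)
Conditions: mCPBA (1.05 equiv), TsOH·H2O (1.05 equiv), MeCN, rt → 40 °C, 30 min; then 2 (1.05 equiv), rt, 15 min; Et2O trituration
Reagents that add atoms: p-toluenesulfonic acid, Cc1ccc(cc1)S(=O)(=O)O
Why: Peracid oxidation of the aryl iodide in the presence of TsOH gives the Koser-type λ3-iodane 3, which the very nucleophilic 1,3,5-trimethoxybenzene attacks through its ring carbon (one-pot diaryliodonium salt synthesis, SEAr on the arene), so that the trimethoxyphenyl ring of 1 becomes an aryl cation equivalent and the 2,4,6-trimethoxyphenyl group is the non-transferred ligand.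

Step 2
Reactants: 5 2,4,6-trimethoxyphenol; 4 (3,4,5-trimethoxyphenyl)(2,4,6-trimethoxyphenyl)iodonium tosylate
Product: 6 1,3,5-trimethoxy-2-(3,4,5-trimethoxyphenoxy)benzene
Conditions: K2CO3 (2 equiv), 4 (1.2 equiv), degassed MeCN, 60 °C, Ar, dark
Reagents that add atoms: none
Why: Metal-free O-arylation of a phenoxide with a diaryliodonium salt (ligand exchange at iodine(III), then ligand coupling) transfers the less electron-rich 3,4,5-trimethoxyphenyl group and expels 2-iodo-1,3,5-trimethoxybenzene, and this reaction type tolerates two ortho substituents on the phenol; no stereocentre is formed.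

Step 3
Reactants: 6 1,3,5-trimethoxy-2-(3,4,5-trimethoxyphenoxy)benzene
Product: 7 2,6-dimethoxy-4-(2,4,6-trimethoxyphenoxy)phenol
Conditions: BCl3 (1.3 equiv), CH2Cl2, −20 °C → rt (TLC control); H2O work-up
Reagents that add atoms: none
Why: Regioselective BCl3 O-demethylation of a hindered aryl methyl ether: the central methoxy group of the 1,2,3-trimethoxy unit is the only one forced out of the ring plane by two ortho oxygens, which makes it the most Lewis basic and the one that is cleaved, while the five other methoxy groups and the diaryl ether stay intact.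

Step 4
Reactants: 7 2,6-dimethoxy-4-(2,4,6-trimethoxyphenoxy)phenol; 4 (3,4,5-trimethoxyphenyl)(2,4,6-trimethoxyphenyl)iodonium tosylate
Product: 8 2-[3,5-dimethoxy-4-(3,4,5-trimethoxyphenoxy)phenoxy]-1,3,5-trimethoxybenzene
Conditions: K2CO3 (2 equiv), 4 (1.2 equiv), degassed MeCN, 60 °C, Ar, dark
Reagents that add atoms: none
Why: The same diaryliodonium O-arylation (ligand coupling at iodine(III)) as in step 2, now on the regenerated 2,6-dimethoxyphenol, again with exclusive transfer of the 3,4,5-trimethoxyphenyl group.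

Step 5
Reactants: 8 2-[3,5-dimethoxy-4-(3,4,5-trimethoxyphenoxy)phenoxy]-1,3,5-trimethoxybenzene
Product: 9 4-[2,6-dimethoxy-4-(2,4,6-trimethoxyphenoxy)phenoxy]-2,6-dimethoxyphenol
Conditions: BCl3 (1.3 equiv), CH2Cl2, −20 °C → rt (TLC control); H2O work-up
Reagents that add atoms: none
Why: The same regioselective BCl3 cleavage of a hindered methyl ether as in step 3: of the eight methoxy groups only the central one of the terminal ring is flanked by two ortho oxygens, so only it is removed.

Step 6
Reactants: 9 4-[2,6-dimethoxy-4-(2,4,6-trimethoxyphenoxy)phenoxy]-2,6-dimethoxyphenol; 4 (3,4,5-trimethoxyphenyl)(2,4,6-trimethoxyphenyl)iodonium tosylate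
Product: 10 2-{4-[3,5-dimethoxy-4-(3,4,5-trimethoxyphenoxy)phenoxy]-3,5-dimethoxyphenoxy}-1,3,5-trimethoxybenzene
Conditions: K2CO3 (2 equiv), 4 (1.3 equiv), degassed MeCN, 60 °C, Ar, dark
Reagents that add atoms: none
Why: The third diaryliodonium O-arylation (ligand coupling at iodine(III)) attaches ring D to the hindered phenol of the trimer and completes the tetra-aryl triether skeleton, with all ten oxygens in place as methyl ethers.

Step 7
Reactants: 10 2-{4-[3,5-dimethoxy-4-(3,4,5-trimethoxyphenoxy)phenoxy]-3,5-dimethoxyphenoxy}-1,3,5-trimethoxybenzene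
Product: 11 2-{4-[3,5-dihydroxy-4-(3,4,5-trihydroxyphenoxy)phenoxy]-3,5-dihydroxyphenoxy}benzene-1,3,5-triol (CNP0333502.0)
Conditions: BBr3 (20 equiv), CH2Cl2, −78 °C → rt, 24 h; H2O quench at 0 °C; RP-C18 with degassed H2O/MeOH, Ar
Reagents that add atoms: none
Why: Exhaustive BBr3 O-demethylation (boron coordination to each ether oxygen, then SN2 attack of bromide on methyl) frees all ten phenols, while the three diaryl ether bonds, which offer no alkyl carbon for attack, survive.

**Compound list**

1 | 5-iodo-1,2,3-trimethoxybenzene | COc1cc(I)cc(OC)c1OC | starting material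
2 | 1,3,5-trimethoxybenzene | COc1cc(OC)cc(OC)c1 | starting material
3 | 5-[hydroxy(tosyloxy)-λ3-iodanyl]-1,2,3-trimethoxybenzene (Koser-type iodane, formed in situ) | COc1cc(I(O)OS(=O)(=O)c2ccc(C)cc2)cc(OC)c1OC | intermediate
4 | (3,4,5-trimethoxyphenyl)(2,4,6-trimethoxyphenyl)iodonium tosylate | COc1cc(OC)c([I+]c2cc(OC)c(OC)c(OC)c2)c(OC)c1.Cc1ccc(cc1)S(=O)(=O)[O-] | intermediate
5 | 2,4,6-trimethoxyphenol | COc1cc(OC)c(O)c(OC)c1 | starting material
6 | 1,3,5-trimethoxy-2-(3,4,5-trimethoxyphenoxy)benzene | COc1cc(OC)c(Oc2cc(OC)c(OC)c(OC)c2)c(OC)c1 | intermediate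
7 | 2,6-dimethoxy-4-(2,4,6-trimethoxyphenoxy)phenol | COc1cc(OC)c(Oc2cc(OC)c(O)c(OC)c2)c(OC)c1 | intermediate
8 | 2-[3,5-dimethoxy-4-(3,4,5-trimethoxyphenoxy)phenoxy]-1,3,5-trimethoxybenzene | COc1cc(OC)c(Oc2cc(OC)c(Oc3cc(OC)c(OC)c(OC)c3)c(OC)c2)c(OC)c1 | intermediate
9 | 4-[2,6-dimethoxy-4-(2,4,6-trimethoxyphenoxy)phenoxy]-2,6-dimethoxyphenol | COc1cc(OC)c(Oc2cc(OC)c(Oc3cc(OC)c(O)c(OC)c3)c(OC)c2)c(OC)c1 | intermediate
10 | 2-{4-[3,5-dimethoxy-4-(3,4,5-trimethoxyphenoxy)phenoxy]-3,5-dimethoxyphenoxy}-1,3,5-trimethoxybenzene | COc1cc(OC)c(Oc2cc(OC)c(Oc3cc(OC)c(Oc4cc(OC)c(OC)c(OC)c4)c(OC)c3)c(OC)c2)c(OC)c1 | intermediate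
11 | 2-{4-[3,5-dihydroxy-4-(3,4,5-trihydroxyphenoxy)phenoxy]-3,5-dihydroxyphenoxy}benzene-1,3,5-triol | Oc1cc(O)c(Oc2cc(O)c(Oc3cc(O)c(Oc4cc(O)c(O)c(O)c4)c(O)c3)c(O)c2)c(O)c1 | target

**Step count and risks**

Total step count: 7. Longest linear sequence: 7 (steps 1–7; salt 4 is made once, in at least 4 equivalents relative to 5, and used in steps 2, 4 and 6).

Steps most likely to fail:

Step 5 (single demethylation of 8; it has more competing methoxy groups than step 3). The risk is over-cleavage, or cleavage of a singly flanked methoxy group once the boron aryloxide chelates a neighbour. The fallback sets out from 7 and 1 and comes back at 9; it carries the latent phenol as a benzyl ether, so no selective ether cleavage on the oligomer is needed. Iodide 1 is demethylated at its hindered central oxygen at the monomer stage, where no other ring competes (BCl3, CH2Cl2, 0 °C), to give 4-iodo-2,6-dimethoxyphenol F1. Benzylation (BnBr, K2CO3, DMF) gives 2-(benzyloxy)-5-iodo-1,3-dimethoxybenzene F2. Oxidation with mCPBA/TsOH·H2O in MeCN gives, without isolation, 2-(benzyloxy)-5-[hydroxy(tosyloxy)-λ3-iodanyl]-1,3-dimethoxybenzene F3, which is quenched with 2 to give [4-(benzyloxy)-3,5-dimethoxyphenyl](2,4,6-trimethoxyphenyl)iodonium tosylate F4. Phenol 7 is O-arylated with this salt (K2CO3, MeCN, 60 °C) to 2-{4-[4-(benzyloxy)-3,5-dimethoxyphenoxy]-3,5-dimethoxyphenoxy}-1,3,5-trimethoxybenzene F5, and hydrogenolysis (H2, Pd/C, EtOAc/MeOH, rt) gives 9.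

Step 6 (O-arylation of the trimeric phenol 9 with 4). The risk is slow ligand coupling with the large, hindered phenoxide and competing one-electron oxidation of this electron-rich phenoxide by the iodonium salt. The fallback sets out from 9 and 1 and comes back at 10; it makes no new compound (none F0). It is a copper-catalysed Ullmann-type etherification of 9 with the aryl iodide 1 itself (CuI, picolinic acid, K3PO4, DMSO, 90 °C, Ar), which forms the same aryl–O bond with normal polarity at the aryl carbon. The same coupling with 1 could stand in for steps 2 and 4, where it gives 6 and 8.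

Step 7 (ten-fold demethylation and isolation of the free polyphenol). The risk is incomplete cleavage to inseparable partly methylated phenols and air oxidation of the pyrogallol- and hydroquinone-type rings during chromatography. The fallback sets out from 10 and comes back at 11. The methyl ethers are cleaved with AlCl3/EtSH (CH2Cl2, 0 °C → rt; hard acid/soft nucleophile dealkylation). The crude phenol is acetylated at once (Ac2O, pyridine, DMAP) and the air-stable 2-{4-[3,5-diacetoxy-4-(3,4,5-triacetoxyphenoxy)phenoxy]-3,5-diacetoxyphenoxy}benzene-1,3,5-triyl triacetate F6 is purified on silica. Acid-catalysed methanolysis (degassed HCl/MeOH, rt, Ar) then releases 11 with only volatile by-products.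

**Further compounds**

F1 | step 5 | 4-iodo-2,6-dimethoxyphenol | COc1cc(I)cc(OC)c1O
F2 | step 5 | 2-(benzyloxy)-5-iodo-1,3-dimethoxybenzene | COc1cc(I)cc(OC)c1OCc1ccccc1
F3 | step 5 | 2-(benzyloxy)-5-[hydroxy(tosyloxy)-λ3-iodanyl]-1,3-dimethoxybenzene | COc1cc(I(O)OS(=O)(=O)c2ccc(C)cc2)cc(OC)c1OCc1ccccc1
F4 | step 5 | [4-(benzyloxy)-3,5-dimethoxyphenyl](2,4,6-trimethoxyphenyl)iodonium tosylate | COc1cc(OC)c([I+]c2cc(OC)c(OCc3ccccc3)c(OC)c2)c(OC)c1.Cc1ccc(cc1)S(=O)(=O)[O-]
F5 | step 5 | 2-{4-[4-(benzyloxy)-3,5-dimethoxyphenoxy]-3,5-dimethoxyphenoxy}-1,3,5-trimethoxybenzene | COc1cc(OC)c(Oc2cc(OC)c(Oc3cc(OC)c(OCc4ccccc4)c(OC)c3)c(OC)c2)c(OC)c1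
F0 | step 6 | none | none
F6 | step 7 | 2-{4-[3,5-diacetoxy-4-(3,4,5-triacetoxyphenoxy)phenoxy]-3,5-diacetoxyphenoxy}benzene-1,3,5-triyl triacetate | CC(=O)Oc1cc(OC(C)=O)c(Oc2cc(OC(C)=O)c(Oc3cc(OC(C)=O)c(Oc4cc(OC(C)=O)c(OC(C)=O)c(OC(C)=O)c4)c(OC(C)=O)c3)c(OC(C)=O)c2)c(OC(C)=O)c1
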